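**Retrosynthetic overview**

- Broussoflavonol F is 8,3′-diprenylkaempferol. The strategy rests on ring C, the pyran-4-one: the C4 carbonyl lies between C4a of ring A and C3, and O1 bridges C8a and C2. Ring C is therefore cut into an ortho-iodophenol (ring A, iodine on C4a, free hydroxyl on C8a), carbon monoxide (C4) and an arylacetylene (C3, C2 and ring B).
- The 3-hydroxyl is added afterwards at C3 by lithiation, borylation and oxidation; the three MOM ethers come off last.
- Ring A partner: phloroglucinol → bis-MOM ether → ortho-iodide → O-(1,1-dimethylpropargyl) ether → semi-hydrogenation → Claisen shift to the one ortho carbon still bearing hydrogen (the future C8).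
- Ring B partner: 4-hydroxybenzaldehyde through the same propargylation, semi-hydrogenation and Claisen sequence, then MOM protection and Ohira–Bestmann alkynylation.
- Ring order: rings A and B are bought as arenes; ring C is the only ring formed, in step 11.

Key step: step 11

Remark on the chemistry: flavone numbering is used throughout. The target has no stereocentre; the transient Claisen dienones are racemic and the enaminone of the key step has no fixed alkene geometry, and both features vanish in the same flask. Commercial 3-chloro-3-methylbut-1-yne serves as the 1,1-dimethylpropargyl donor.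

**Route**

Step 1
Reactants: 1 phloroglucinol
Product: 2 3,5-bis(methoxymethoxy)phenol
Conditions: MOMCl (2.0 equiv), i-Pr2NEt, THF/DMF, 0 °C → rt; chromatography, mono- and tris-ethers recycled
Reagents that add atoms: chloromethyl methyl ether, COCCl
Why: O-alkylation (MOM protection) of three equivalent hydroxyls with two equivalents of MOMCl should give the bis-ether as the main statistical product, and because the hydroxyls are equivalent only the degree of protection, not its position, has to be controlled.

Step 2
Reactants: 2 3,5-bis(methoxymethoxy)phenol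
Product: 3 2-iodo-3,5-bis(methoxymethoxy)phenol
Conditions: NIS (1.0 equiv, slow addition), CH2Cl2, −78 → 0 °C, dark
Reagents that add atoms: N-iodosuccinimide, O=C1CCC(=O)N1I
Why: Electrophilic aromatic iodination of the free phenol in a non-polar solvent should go ortho to the hydroxyl (C2), since this site is less hindered than C4 between the two MOM ethers, occurs twice and is reached through a hydrogen-bonded NIS–phenol complex, while one equivalent at low temperature limits di-iodination.

Step 3
Reactants: 3 2-iodo-3,5-bis(methoxymethoxy)phenol; 4 3-chloro-3-methylbut-1-yne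
Product: 5 2-iodo-1,5-bis(methoxymethoxy)-3-[(2-methylbut-3-yn-2-yl)oxy]benzene
Conditions: CuCl2·2H2O (1 mol%), DBU, MeCN, 0 °C
Reagents that add atoms: none
Why: Copper-catalysed propargylic substitution of the tertiary propargylic chloride by the phenoxide should give the hindered aryl 1,1-dimethylpropargyl ether at 0 °C, where neither the aryl iodide nor the MOM ethers react.

Step 4
Reactants: 5 2-iodo-1,5-bis(methoxymethoxy)-3-[(2-methylbut-3-yn-2-yl)oxy]benzene
Product: 6 2-iodo-1,5-bis(methoxymethoxy)-3-[(2-methylbut-3-en-2-yl)oxy]benzene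
Conditions: H2 (1 atm), Pd/CaCO3 poisoned with Pb(OAc)2 (Lindlar catalyst), quinoline, EtOAc, rt, stopped after one equivalent of H2
Reagents that add atoms: none
Why: Lindlar semi-hydrogenation should stop at the terminal alkene, the poisoned catalyst without added base should leave the aryl C–I bond intact, and working at room temperature avoids the propargyl Claisen path to a chromene.

Step 5
Reactants: 6 2-iodo-1,5-bis(methoxymethoxy)-3-[(2-methylbut-3-en-2-yl)oxy]benzene
Product: 8 2-iodo-3,5-bis(methoxymethoxy)-6-(3-methylbut-2-en-1-yl)phenol, via Claisen dienone 7 (not isolated)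
Conditions: toluene, 110 °C, dark
Reagents that add atoms: none
Why: In this aromatic Claisen rearrangement the 1,1-dimethylallyl group is delivered with allylic inversion as a prenyl group to the only ortho carbon that carries hydrogen (the other carries iodine), and tautomerisation of dienone 7 restores the phenol.

Step 6
Reactants: 9 4-hydroxybenzaldehyde; 4 3-chloro-3-methylbut-1-yne
Product: 10 4-[(2-methylbut-3-yn-2-yl)oxy]benzaldehyde
Conditions: CuCl2·2H2O (1 mol%), DBU, MeCN, 0 °C → rt
Reagents that add atoms: none
Why: The same copper-catalysed propargylic etherification works well with acidic, electron-poor phenols such as this one.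

Step 7
Reactants: 10 4-[(2-methylbut-3-yn-2-yl)oxy]benzaldehyde
Product: 11 4-[(2-methylbut-3-en-2-yl)oxy]benzaldehyde
Conditions: H2 (1 atm), Pd/CaCO3 poisoned with Pb(OAc)2 (Lindlar catalyst), quinoline, EtOAc, rt
Reagents that add atoms: none
Why: Lindlar semi-hydrogenation reduces the terminal alkyne to the alkene and leaves the aldehyde untouched.

Step 8
Reactants: 11 4-[(2-methylbut-3-en-2-yl)oxy]benzaldehyde
Product: 13 4-hydroxy-3-(3-methylbut-2-en-1-yl)benzaldehyde, via Claisen dienone 12 (not isolated)
Conditions: o-xylene, 140 °C, sealed tube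
Reagents that add atoms: none
Why: In this aromatic Claisen rearrangement the two ortho carbons are equivalent and the para carbon is blocked by the formyl group, so a single 3-prenylphenol should form after tautomerisation of dienone 12.

Step 9
Reactants: 13 4-hydroxy-3-(3-methylbut-2-en-1-yl)benzaldehyde
Product: 14 4-(methoxymethoxy)-3-(3-methylbut-2-en-1-yl)benzaldehyde
Conditions: MOMCl, i-Pr2NEt, CH2Cl2, 0 °C → rt
Reagents that add atoms: chloromethyl methyl ether, COCCl
Why: MOM protection (O-alkylation) of the acidic para-formyl phenol is straightforward and masks the hydroxyl for the basic steps that follow.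

Step 10
Reactants: 14 4-(methoxymethoxy)-3-(3-methylbut-2-en-1-yl)benzaldehyde
Product: 15 4-ethynyl-1-(methoxymethoxy)-2-(3-methylbut-2-en-1-yl)benzene
Conditions: dimethyl (1-diazo-2-oxopropyl)phosphonate, K2CO3, MeOH, rt
Reagents that add atoms: dimethyl (1-diazo-2-oxopropyl)phosphonate, COP(=O)(OC)C(=[N+]=[N-])C(C)=O
Why: Seyferth–Gilbert homologation with the Ohira–Bestmann reagent converts the aryl aldehyde into the terminal alkyne under mild methanolic carbonate conditions that spare the MOM ether and the prenyl group.

Step 11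
Reactants: 8 2-iodo-3,5-bis(methoxymethoxy)-6-(3-methylbut-2-en-1-yl)phenol; 15 4-ethynyl-1-(methoxymethoxy)-2-(3-methylbut-2-en-1-yl)benzene; 16 carbon monoxide
Product: 19 5,7-bis(methoxymethoxy)-2-[4-(methoxymethoxy)-3-(3-methylbut-2-en-1-yl)phenyl]-8-(3-methylbut-2-en-1-yl)-4H-chromen-4-one, via aryl ynone 17 (not isolated), via diethylamino enone 18 (not isolated)
Conditions: PdCl2(dppf) (5 mol%), CO (20 atm), Et2NH, 120 °C
Reagents that add atoms: none
Why: Zerovalent palladium inserts into the C4a–I bond of 8, CO insertion gives the aroylpalladium iodide, and coupling with the amine-generated acetylide of 15 followed by reductive elimination forms C4–C4a and C3–C4 in ynone 17. Diethylamine then adds to the ynone to give enaminone 18, and the ortho-hydroxyl (O1) attacks C2 and expels the amine, a 6-endo-trig addition–elimination that forms O1–C2 and closes ring C. This is the known palladium-catalysed carbonylative annulation of ortho-iodophenols with terminal alkynes in a secondary amine. No stereocentre is formed. The step needs carbonylative instead of direct alkynylation, which the CO pressure and the absence of copper secure, and six- instead of five-membered closure, which the enaminone pathway secures because the oxygen attacks the carbon bearing nitrogen. The 8-prenyl regiochemistry cannot drift, since iodine marks C4a, the only free hydroxyl sits on C8a next to the prenyl carbon, and the other oxygens are MOM ethers.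

Step 12
Reactants: 19 5,7-bis(methoxymethoxy)-2-[4-(methoxymethoxy)-3-(3-methylbut-2-en-1-yl)phenyl]-8-(3-methylbut-2-en-1-yl)-4H-chromen-4-one
Product: 22 3-hydroxy-5,7-bis(methoxymethoxy)-2-[4-(methoxymethoxy)-3-(3-methylbut-2-en-1-yl)phenyl]-8-(3-methylbut-2-en-1-yl)-4H-chromen-4-one, via 3-lithioflavone 20 (not isolated), via lithium trimethoxyborate 21 (not isolated)
Conditions: LiN(i-Pr)2 (commercial solution, 1.5 equiv), THF, −78 °C; B(OMe)3, −78 → 0 °C; 30% aq H2O2, 0 °C → rt
Reagents that add atoms: hydrogen peroxide, OO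
Why: Carbonyl-directed lithiation of the flavone at C3 with a lithium amide, borylation and peroxide oxidation (boron-to-oxygen shift with retention) is a known way from flavones to flavonols, and the amide base at −78 °C and the basic peroxide should spare the MOM ethers and the prenyl alkenes.

Step 13
Reactants: 22 3-hydroxy-5,7-bis(methoxymethoxy)-2-[4-(methoxymethoxy)-3-(3-methylbut-2-en-1-yl)phenyl]-8-(3-methylbut-2-en-1-yl)-4H-chromen-4-one
Product: 23 Broussoflavonol F
Conditions: 3 M aq HCl/MeOH (1:5), 45 °C, stopped as soon as the last MOM ether is gone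
Reagents that add atoms: none
Why: Acid-catalysed acetal exchange with methanol removes the three MOM ethers, and dilute acid at moderate temperature keeps protonation of the prenyl alkenes (chroman formation with the neighbouring hydroxyls) slow.

**Compound list**

1 | phloroglucinol | Oc1cc(O)cc(O)c1 | starting material
2 | 3,5-bis(methoxymethoxy)phenol | COCOc1cc(O)cc(OCOC)c1 | intermediate
3 | 2-iodo-3,5-bis(methoxymethoxy)phenol | Oc1cc(OCOC)cc(OCOC)c1I | intermediate
4 | 3-chloro-3-methylbut-1-yne | CC(C)(Cl)C#C | starting material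
5 | 2-iodo-1,5-bis(methoxymethoxy)-3-[(2-methylbut-3-yn-2-yl)oxy]benzene | C#CC(C)(C)Oc1cc(OCOC)cc(OCOC)c1I | intermediate
6 | 2-iodo-1,5-bis(methoxymethoxy)-3-[(2-methylbut-3-en-2-yl)oxy]benzene | C=CC(C)(C)Oc1cc(OCOC)cc(OCOC)c1I | intermediate
7 | 2-iodo-3,5-bis(methoxymethoxy)-6-(3-methylbut-2-en-1-yl)cyclohexa-2,4-dien-1-one (racemic, not isolated) | O=C1C(I)=C(OCOC)C=C(OCOC)C1CC=C(C)C | intermediate
8 | 2-iodo-3,5-bis(methoxymethoxy)-6-(3-methylbut-2-en-1-yl)phenol | Oc1c(I)c(OCOC)cc(OCOC)c1CC=C(C)C | intermediate
9 | 4-hydroxybenzaldehyde | O=Cc1ccc(O)cc1 | starting material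
10 | 4-[(2-methylbut-3-yn-2-yl)oxy]benzaldehyde | C#CC(C)(C)Oc1ccc(C=O)cc1 | intermediate
11 | 4-[(2-methylbut-3-en-2-yl)oxy]benzaldehyde | C=CC(C)(C)Oc1ccc(C=O)cc1 | intermediate
12 | 3-(3-methylbut-2-en-1-yl)-4-oxocyclohexa-1,5-diene-1-carbaldehyde (racemic, not isolated) | O=C1C=CC(C=O)=CC1CC=C(C)C | intermediate
13 | 4-hydroxy-3-(3-methylbut-2-en-1-yl)benzaldehyde | O=Cc1ccc(O)c(CC=C(C)C)c1 | intermediate
14 | 4-(methoxymethoxy)-3-(3-methylbut-2-en-1-yl)benzaldehyde | O=Cc1ccc(OCOC)c(CC=C(C)C)c1 | intermediate
15 | 4-ethynyl-1-(methoxymethoxy)-2-(3-methylbut-2-en-1-yl)benzene | C#Cc1ccc(OCOC)c(CC=C(C)C)c1 | intermediate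
16 | carbon monoxide | [C-]#[O+] | starting material
17 | 1-[2-hydroxy-4,6-bis(methoxymethoxy)-3-(3-methylbut-2-en-1-yl)phenyl]-3-[4-(methoxymethoxy)-3-(3-methylbut-2-en-1-yl)phenyl]prop-2-yn-1-one (not isolated) | O=C(C#Cc1ccc(OCOC)c(CC=C(C)C)c1)c1c(O)c(CC=C(C)C)c(OCOC)cc1OCOC | intermediate
18 | 3-(diethylamino)-1-[2-hydroxy-4,6-bis(methoxymethoxy)-3-(3-methylbut-2-en-1-yl)phenyl]-3-[4-(methoxymethoxy)-3-(3-methylbut-2-en-1-yl)phenyl]prop-2-en-1-one (alkene geometry not fixed, not isolated) | CCN(CC)C(=CC(=O)c1c(O)c(CC=C(C)C)c(OCOC)cc1OCOC)c1ccc(OCOC)c(CC=C(C)C)c1 | intermediate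
19 | 5,7-bis(methoxymethoxy)-2-[4-(methoxymethoxy)-3-(3-methylbut-2-en-1-yl)phenyl]-8-(3-methylbut-2-en-1-yl)-4H-chromen-4-one | O=c1cc(-c2ccc(OCOC)c(CC=C(C)C)c2)oc2c(CC=C(C)C)c(OCOC)cc(OCOC)c12 | intermediate
20 | 3-lithio derivative of 19 (not isolated) | [Li]c1c(-c2ccc(OCOC)c(CC=C(C)C)c2)oc2c(CC=C(C)C)c(OCOC)cc(OCOC)c2c1=O | intermediate
21 | lithium trimethoxy(flavon-3-yl)borate derived from 20 (not isolated) | [Li+].CO[B-](OC)(OC)c1c(-c2ccc(OCOC)c(CC=C(C)C)c2)oc2c(CC=C(C)C)c(OCOC)cc(OCOC)c2c1=O | intermediate
22 | 3-hydroxy-5,7-bis(methoxymethoxy)-2-[4-(methoxymethoxy)-3-(3-methylbut-2-en-1-yl)phenyl]-8-(3-methylbut-2-en-1-yl)-4H-chromen-4-one | O=c1c(O)c(-c2ccc(OCOC)c(CC=C(C)C)c2)oc2c(CC=C(C)C)c(OCOC)cc(OCOC)c12 | intermediate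
23 | Broussoflavonol F, 3,5,7-trihydroxy-2-[4-hydroxy-3-(3-methylbut-2-en-1-yl)phenyl]-8-(3-methylbut-2-en-1-yl)-4H-chromen-4-one | CC(C)=CCc1cc(-c2oc3c(CC=C(C)C)c(O)cc(O)c3c(=O)c2O)ccc1O | target

**Totals**

Total step count: 13.
Longest linear sequence: 8 steps (steps 1–5, then 11–13); the ring B branch (steps 6–10) is 5 steps.

**Steps most likely to fail**

1. Step 11. Oxidative addition at the electron-rich C–I bond flanked by two oxygen substituents may be slow. Direct, non-carbonylative alkynylation followed by five-membered closure to a 2-arylbenzofuran, or capture of the aroylpalladium by diethylamine to an amide, could then compete. Fallback, from 8 and 15 back to 19: the same three bonds are made stepwise, with a formyl carbon in place of CO. Iodophenol 8 is treated with n-BuLi (2.2 equiv, THF, −78 °C; phenoxide formation, then iodine–lithium exchange) and DMF to give 2-hydroxy-4,6-bis(methoxymethoxy)-3-(3-methylbut-2-en-1-yl)benzaldehyde F1. The lithium acetylide of 15 (n-BuLi, THF, −78 °C, 2.2 equiv) adds to F1 to give racemic 1-[2-hydroxy-4,6-bis(methoxymethoxy)-3-(3-methylbut-2-en-1-yl)phenyl]-3-[4-(methoxymethoxy)-3-(3-methylbut-2-en-1-yl)phenyl]prop-2-yn-1-ol F2. MnO2 in CH2Cl2 oxidises F2 to ynone 17, and Et2NH in EtOH at room temperature takes 17 through enaminone 18 to flavone 19.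

2. Step 12. The amide base may deprotonate the benzylic–allylic CH2 of a prenyl group or C6 between the two MOM ethers instead of C3, and the borate may lose boron by protonation before it is oxidised. Fallback, from 19 back to 23: a hypervalent-iodine oxygenation that needs no strong base. Flavone 19 with PhI(OAc)2 and KOH in MeOH (0 °C → rt) should add methoxide at C2 and oxygenate C3, giving 2,4,4-trimethoxy-5,7-bis(methoxymethoxy)-2-[4-(methoxymethoxy)-3-(3-methylbut-2-en-1-yl)phenyl]-8-(3-methylbut-2-en-1-yl)chroman-3-ol F3 (racemic, relative configuration not relied upon). 3 M HCl in MeOH at 45 °C then hydrolyses the dimethyl acetal, eliminates methanol across C2–C3 and removes the MOM ethers in one flask, so the fallback rejoins the route at target 23 and replaces steps 12 and 13.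

3. Step 2. The iodinating agent may attack C4 (para to the hydroxyl, between the MOM ethers) or iodinate twice, which would send the wrong substitution pattern forward. Fallback, from 2 back to 3: directed ortho-metalation in place of electrophilic substitution. Phenol 2 with ClC(O)NEt2 and K2CO3 in MeCN (reflux) gives 3,5-bis(methoxymethoxy)phenyl N,N-diethylcarbamate F4. s-BuLi/TMEDA in THF at −78 °C lithiates between the carbamate (the strongest oxygen director) and a MOM ether, and I2 gives 2-iodo-3,5-bis(methoxymethoxy)phenyl N,N-diethylcarbamate F5. KOH in EtOH at reflux removes the carbamate and returns iodophenol 3.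

Further compounds
F1 | step 11 | 2-hydroxy-4,6-bis(methoxymethoxy)-3-(3-methylbut-2-en-1-yl)benzaldehyde | O=Cc1c(O)c(CC=C(C)C)c(OCOC)cc1OCOC
F2 | step 11 | 1-[2-hydroxy-4,6-bis(methoxymethoxy)-3-(3-methylbut-2-en-1-yl)phenyl]-3-[4-(methoxymethoxy)-3-(3-methylbut-2-en-1-yl)phenyl]prop-2-yn-1-ol (racemic) | OC(C#Cc1ccc(OCOC)c(CC=C(C)C)c1)c1c(O)c(CC=C(C)C)c(OCOC)cc1OCOC
F3 | step 12 | 2,4,4-trimethoxy-5,7-bis(methoxymethoxy)-2-[4-(methoxymethoxy)-3-(3-methylbut-2-en-1-yl)phenyl]-8-(3-methylbut-2-en-1-yl)chroman-3-ol (racemic, relative configuration unassigned) | COC1(OC)c2c(OCOC)cc(OCOC)c(CC=C(C)C)c2OC(OC)(c2ccc(OCOC)c(CC=C(C)C)c2)C1O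
F4 | step 2 | 3,5-bis(methoxymethoxy)phenyl N,N-diethylcarbamate | CCN(CC)C(=O)Oc1cc(OCOC)cc(OCOC)c1
F5 | step 2 | 2-iodo-3,5-bis(methoxymethoxy)phenyl N,N-diethylcarbamate | CCN(CC)C(=O)Oc1cc(OCOC)cc(OCOC)c1I
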